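**Plan**

- Labels: carbocycle C1 (quaternary, allyl) – C2 – C3 (OMe) – C4=C5 – C6 (C=O); side chain C8 (CHMe) – C7 (CHOH–aryl).
- Enabling feature: the oxygens on C3 and C6 of the six-membered ring stand 1,4 to each other across C4=C5, so both C–O bonds are cut together back to the C3=C4–C5=C6 cyclohexadiene.
- Further cuts: C3=C4 back to a C4 enone, C5–C6 (aldol ring opening), C1–allyl, C1–C2, and C7–C8.
- Forward: crotylboration of veratraldehyde joins C7–C8; a cis γ-lactone (O–C7–C8–C1–C6) is built and alkylated at C1, first with the masked 3-oxobutyl chain (C2–C5), then with allyl bromide. The lactone is reduced, C7–O silylated, C6 oxidised, and the only carbocycle closes by aldol condensation; a Shapiro reaction gives the diene, palladium adds two acetates, and five functional-group steps finish.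
- Stereochemistry: C7 (S) and C8 (R) from the catalyst-controlled syn crotylboration; C1 from the second lactone alkylation, anti to the cis methyl/aryl pair; C3 (S) from acetate attack anti to palladium held on the allyl face; the C6 centre of the diacetate is erased by oxidation.

Key step: step 13

Remark: (S)-TRIP is taken as the acid enantiomer that sends the crotyl group to the Si face of an aryl aldehyde; the labels C1 to C8 above are used for all intermediates.

**Route**

Step 1
Reactants: 1 veratraldehyde; 2 (Z)-crotylboronic acid pinacol ester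
Product: 4 (1S,2R)-1-(3,4-dimethoxyphenyl)-2-methylbut-3-en-1-ol, via pinacol borate ester 3 (not isolated)
Conditions: (S)-TRIP [(S)-3,3'-bis(2,4,6-triisopropylphenyl)-1,1'-binaphthyl-2,2'-diyl hydrogen phosphate] (5 mol %), toluene, −30 °C; then H2O work-up
Reagents that add atoms: none
Why: Chiral-phosphoric-acid-catalysed crotylboration through a closed chair (Zimmerman–Traxler) transition state, in which the Z boronate gives the syn C7/C8 pair and addition to the aldehyde Si face makes C7 S and C8 R.

Step 2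
Reactants: 4 (1S,2R)-1-(3,4-dimethoxyphenyl)-2-methylbut-3-en-1-ol
Product: 6 (1S,2R)-1-(3,4-dimethoxyphenyl)-2-methylbutane-1,4-diol, via B-alkyl-9-BBN adduct 5 (not isolated)
Conditions: 9-BBN (2.2 equiv), THF, 0 → 25 °C; then aq. NaOH, H2O2, 0 °C
Reagents that add atoms: hydrogen peroxide, OO
Why: Anti-Markovnikov hydroboration–oxidation should place the new hydroxyl on the terminal carbon (the future C6) and leave C7 and C8 untouched.

Step 3
Reactants: 6 (1S,2R)-1-(3,4-dimethoxyphenyl)-2-methylbutane-1,4-diol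
Product: 8 (4R,5S)-5-(3,4-dimethoxyphenyl)-4-methyldihydrofuran-2(3H)-one (cis lactone), via lactol 7 (not isolated)
Conditions: TEMPO (10 mol %), PhI(OAc)2 (2.5 equiv), CH2Cl2, 25 °C
Reagents that add atoms: none
Why: Oxidative lactonisation of a 1,4-diol, in which the oxoammonium oxidant takes the primary alcohol, the aldehyde is trapped by the C7 hydroxyl and the lactol is oxidised on, keeping methyl and aryl cis.

Step 4
Reactants: 9 2-(2-bromoethyl)-2-methyl-1,3-dioxolane
Product: 10 2-(2-iodoethyl)-2-methyl-1,3-dioxolane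
Conditions: NaI, NaHCO3, acetone, reflux
Reagents that add atoms: sodium iodide, [Na+].[I-]
Why: Finkelstein halide exchange, driven by precipitation of NaBr, should give the more reactive primary iodide.

Step 5
Reactants: 8 cis lactone; 10 2-(2-iodoethyl)-2-methyl-1,3-dioxolane
Product: 12 (3R,4R,5S)-5-(3,4-dimethoxyphenyl)-4-methyl-3-[2-(2-methyl-1,3-dioxolan-2-yl)ethyl]dihydrofuran-2(3H)-one, via lithium enolate 11 (not isolated)
Conditions: LiN(i-Pr)2 (LDA, 1.05 equiv), THF, −78 °C; then 10, DMPU, −78 → −20 °C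
Reagents that add atoms: none
Why: SN2 alkylation of the lactone enolate forms C1–C2 with the chain entering anti to the C8 methyl, a centre that is made planar again in step 6 so only the constitution matters here.

Step 6
Reactants: 12 mono-alkylated lactone; 13 allyl bromide
Product: 15 (3R,4R,5S)-3-allyl-5-(3,4-dimethoxyphenyl)-4-methyl-3-[2-(2-methyl-1,3-dioxolan-2-yl)ethyl]dihydrofuran-2(3H)-one, via lithium enolate 14 (not isolated)
Conditions: LiN(i-Pr)2 (LDA, 1.2 equiv), THF, −78 → −40 °C; then allyl bromide, DMPU, −78 → 0 °C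
Reagents that add atoms: none
Why: Enolate alkylation under steric approach control on a five-membered ring, in which allyl bromide meets the fully substituted enolate on the face opposite the cis C8 methyl and C7 aryl groups, so allyl ends trans to the methyl and the quaternary centre C1 is set.

Step 7
Reactants: 15 dialkylated lactone
Product: 16 (2R,3R,4S)-2-allyl-4-(3,4-dimethoxyphenyl)-3-methyl-2-[2-(2-methyl-1,3-dioxolan-2-yl)ethyl]butane-1,4-diol
Conditions: LiAlH4, THF, 0 → 25 °C; then H2O, aq. NaOH
Reagents that add atoms: none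
Why: Hydride reduction of the lactone opens it to the 1,4-diol, turning C6 into CH2OH and freeing the C7 hydroxyl, while ketal, alkene and the three stereocentres are inert.

Step 8
Reactants: 16 diol
Product: 18 C6-O-triethylsilyl C7-O-tert-butyldimethylsilyl bis-ether of diol 16, via C6-O-triethylsilyl mono-ether 17 (not isolated)
Conditions: Et3SiCl (1.05 equiv), imidazole, CH2Cl2, −40 → 0 °C; then TBSOTf, 2,6-lutidine, 0 °C
Reagents that add atoms: chlorotriethylsilane, CC[Si](CC)(CC)Cl; tert-butyldimethylsilyl trifluoromethanesulfonate, CC(C)(C)[Si](C)(C)OS(=O)(=O)C(F)(F)F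
Why: Sequential silylation under steric control, the silyl chloride taking the primary C6 hydroxyl and the stronger silyl triflate then covering the hindered benzylic C7 hydroxyl.

Step 9
Reactants: 18 mixed bis-silyl ether
Product: 19 (2R,3R,4S)-2-allyl-4-[(tert-butyldimethylsilyl)oxy]-4-(3,4-dimethoxyphenyl)-3-methyl-2-[2-(2-methyl-1,3-dioxolan-2-yl)ethyl]butanal
Conditions: (COCl)2, DMSO, CH2Cl2, −78 → −30 °C; then Et3N, −78 → 0 °C
Reagents that add atoms: none
Why: Swern oxidation applied directly to a primary triethylsilyl ether (oxidative desilylation), in which chlorodimethylsulfonium chloride activates the unhindered C6 oxygen and chloride removes the silyl group while the secondary TBS ether stays.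

Step 10
Reactants: 19 aldehyde
Product: 21 (4S)-4-allyl-4-[(1S,2R)-1-[(tert-butyldimethylsilyl)oxy]-1-(3,4-dimethoxyphenyl)propan-2-yl]cyclohex-2-en-1-one, via keto aldehyde 20 (not isolated)
Conditions: PPTS, acetone–H2O, 55 °C; concentrate; then KOH, MeOH, 25 °C
Reagents that add atoms: water, O
Why: Ketal hydrolysis followed by intramolecular aldol condensation (the ring-closing half of a Robinson annulation) forms C5–C6 and the carbocycle, because only the methyl ketone can enolise toward the non-enolisable aldehyde and the silyl group keeps the C7 oxygen from adding to C6 of the enone.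

Step 11
Reactants: 21 enone
Product: 22 tosylhydrazone of enone 21
Conditions: TsNHNH2, THF–MeOH, 25 → 45 °C
Reagents that add atoms: 4-methylbenzenesulfonohydrazide, Cc1ccc(cc1)S(=O)(=O)NN
Why: Condensation of the C4 carbonyl with tosylhydrazide gives the hydrazone needed for the Shapiro reaction.

Step 12
Reactants: 22 tosylhydrazone
Product: 23 (5R)-5-allyl-5-[(1S,2R)-1-[(tert-butyldimethylsilyl)oxy]-1-(3,4-dimethoxyphenyl)propan-2-yl]cyclohexa-1,3-diene
Conditions: LiN(i-Pr)2 (LDA, 3.5 equiv), THF, −78 → 25 °C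
Reagents that add atoms: none
Why: Shapiro reaction of an α,β-unsaturated tosylhydrazone, in which deprotonation at nitrogen and at the C3 methylene, loss of sulfinate and N2, and protonation of the vinyl anion create C3=C4 beside C5=C6 without touching C1.

Step 13
Reactants: 23 diene
Product: 24 (1S,4R,5S)-5-allyl-5-[(1S,2R)-1-[(tert-butyldimethylsilyl)oxy]-1-(3,4-dimethoxyphenyl)propan-2-yl]cyclohex-2-ene-1,4-diyl diacetate (trans diacetate; C3 acetate cis to the side chain)
Conditions: Pd(OAc)2 (5 mol %), p-benzoquinone (20 mol %), MnO2 (1.3 equiv), LiOAc, AcOH, 25 °C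
Reagents that add atoms: acetic acid, CC(=O)O
Why: Divalent palladium should bind the C3=C4–C5=C6 diene on the face carrying the slim allyl group (anti to the branched C8 side chain, helped by ligation of the allyl C=C), and acetate from solution then attacks the open terminus C3 anti to the metal to leave an η3-allylpalladium unit over C4–C6. With benzoquinone on the metal and no chloride present, a palladium-bound acetate migrates cis to C6, the allyl terminus remote from the new C3–O bond, and the zerovalent palladium released is reoxidised by benzoquinone, itself regenerated by MnO2. The closest known reaction type is the chloride-free palladium-catalysed trans-1,4-diacetoxylation of cyclohexa-1,3-dienes with benzoquinone; no ring closes. C3 (S) is controlled by the face of metal coordination, since external attack puts the oxygen cis to the side chain, and C6 (R) by the cis migration on the metal face, which makes the diacetate trans; C6 is made planar again in step 17. The step needs face selectivity, 1,4- over 1,2-addition and reaction at the diene in preference to the isolated allyl alkene; these rest on the size difference of the two C1 substituents, on deactivation of C4 by the adjacent acetoxy group with C6 reached only by intramolecular delivery, and on the far faster binding of a conjugated diene than of a terminal alkene at 25 °C, while the silyl ether keeps the C7 oxygen from attacking C6.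

Step 14
Reactants: 24 trans diacetate
Product: 25 (1R,4S,6S)-6-allyl-6-[(1S,2R)-1-[(tert-butyldimethylsilyl)oxy]-1-(3,4-dimethoxyphenyl)propan-2-yl]-4-hydroxycyclohex-2-en-1-yl acetate
Conditions: K2CO3 (0.3 equiv), MeOH, 0 °C
Reagents that add atoms: none
Why: Base-catalysed transesterification (methanolysis) should be faster at the C3 acetate, flanked by a methylene and the alkene, than at the C6 acetate buried next to quaternary C1, and both stereocentres keep their configuration.

Step 15
Reactants: 25 C3 alcohol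
Product: 26 (1R,4S,6S)-6-allyl-6-[(1S,2R)-1-[(tert-butyldimethylsilyl)oxy]-1-(3,4-dimethoxyphenyl)propan-2-yl]-4-methoxycyclohex-2-en-1-yl acetate
Conditions: MeI, Ag2O, 4 Å molecular sieves, MeCN, 40 °C, dark
Reagents that add atoms: iodomethane, CI
Why: Silver-oxide-mediated O-methylation (a non-basic Williamson-type etherification) should convert the C3 hydroxyl into the methyl ether with retention and without disturbing the C6 acetate.

Step 16
Reactants: 26 methyl ether acetate
Product: 27 (1R,4S,6S)-6-allyl-6-[(1S,2R)-1-[(tert-butyldimethylsilyl)oxy]-1-(3,4-dimethoxyphenyl)propan-2-yl]-4-methoxycyclohex-2-en-1-ol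
Conditions: K2CO3, MeOH, 40 °C
Reagents that add atoms: none
Why: Methanolysis of the remaining hindered acetate frees the allylic C6 hydroxyl.

Step 17
Reactants: 27 C6 alcohol
Product: 28 (4S,6S)-6-allyl-6-[(1S,2R)-1-[(tert-butyldimethylsilyl)oxy]-1-(3,4-dimethoxyphenyl)propan-2-yl]-4-methoxycyclohex-2-en-1-one
Conditions: Dess–Martin periodinane, NaHCO3, CH2Cl2, 0 → 25 °C
Reagents that add atoms: none
Why: Dess–Martin oxidation of the allylic alcohol gives the C6 ketone conjugated with C4=C5, while C1 is quaternary and C3 is not epimerised under buffered conditions.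

Step 18
Reactants: 28 silyl-protected enone
Product: 29 (4S,6S)-6-allyl-6-[(1S,2R)-1-(3,4-dimethoxyphenyl)-1-hydroxypropan-2-yl]-4-methoxycyclohex-2-en-1-one (target)
Conditions: HF·pyridine, pyridine, THF, 0 → 25 °C
Reagents that add atoms: none
Why: Buffered fluoride-mediated desilylation should release the C7 hydroxyl without acid-induced ionisation of the electron-rich benzylic position.

**Compound list**

1 | veratraldehyde (3,4-dimethoxybenzaldehyde) | COc1ccc(C=O)cc1OC | starting material
2 | (Z)-crotylboronic acid pinacol ester | C/C=C\CB1OC(C)(C)C(C)(C)O1 | starting material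
3 | pinacol borate ester of alcohol 4 (not isolated) | C=C[C@@H](C)[C@H](OB1OC(C)(C)C(C)(C)O1)c1ccc(OC)c(OC)c1 | intermediate
4 | (1S,2R)-1-(3,4-dimethoxyphenyl)-2-methylbut-3-en-1-ol | C=C[C@@H](C)[C@H](O)c1ccc(OC)c(OC)c1 | intermediate
5 | (1S,2R)-4-(9-borabicyclo[3.3.1]nonan-9-yl)-1-(3,4-dimethoxyphenyl)-2-methylbutan-1-ol (not isolated) | C[C@H](CCB1C2CCCC1CCC2)[C@H](O)c1ccc(OC)c(OC)c1 | intermediate
6 | (1S,2R)-1-(3,4-dimethoxyphenyl)-2-methylbutane-1,4-diol | OCC[C@@H](C)[C@H](O)c1ccc(OC)c(OC)c1 | intermediate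
7 | (4R,5S)-5-(3,4-dimethoxyphenyl)-4-methyltetrahydrofuran-2-ol, lactol (not isolated) | OC1O[C@H](c2ccc(OC)c(OC)c2)[C@H](C)C1 | intermediate
8 | (4R,5S)-5-(3,4-dimethoxyphenyl)-4-methyldihydrofuran-2(3H)-one, methyl and aryl cis | O=C1O[C@H](c2ccc(OC)c(OC)c2)[C@H](C)C1 | intermediate
9 | 2-(2-bromoethyl)-2-methyl-1,3-dioxolane | CC1(CCBr)OCCO1 | starting material
10 | 2-(2-iodoethyl)-2-methyl-1,3-dioxolane | CC1(CCI)OCCO1 | intermediate
11 | lithium enolate of lactone 8 (not isolated) | [Li+].[O-]C1=C[C@@H](C)[C@@H](c2ccc(OC)c(OC)c2)O1 | intermediate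
12 | (3R,4R,5S)-5-(3,4-dimethoxyphenyl)-4-methyl-3-[2-(2-methyl-1,3-dioxolan-2-yl)ethyl]dihydrofuran-2(3H)-one | O=C1O[C@H](c2ccc(OC)c(OC)c2)[C@H](C)[C@H]1CCC1(C)OCCO1 | intermediate
13 | allyl bromide (3-bromoprop-1-ene) | C=CCBr | starting material
14 | lithium enolate of lactone 12 (not isolated) | [Li+].[O-]C1=C(CCC2(C)OCCO2)[C@@H](C)[C@@H](c2ccc(OC)c(OC)c2)O1 | intermediate
15 | (3R,4R,5S)-3-allyl-5-(3,4-dimethoxyphenyl)-4-methyl-3-[2-(2-methyl-1,3-dioxolan-2-yl)ethyl]dihydrofuran-2(3H)-one, allyl trans to the C4 methyl | O=C1O[C@H](c2ccc(OC)c(OC)c2)[C@H](C)[C@]1(CC=C)CCC1(C)OCCO1 | intermediate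
16 | (2R,3R,4S)-2-allyl-4-(3,4-dimethoxyphenyl)-3-methyl-2-[2-(2-methyl-1,3-dioxolan-2-yl)ethyl]butane-1,4-diol | C=CC[C@@](CO)([C@@H](C)[C@H](O)c1ccc(OC)c(OC)c1)CCC1(C)OCCO1 | intermediate
17 | C6-O-triethylsilyl mono-ether of diol 16 (not isolated) | C=CC[C@@](CO[Si](CC)(CC)CC)([C@@H](C)[C@H](O)c1ccc(OC)c(OC)c1)CCC1(C)OCCO1 | intermediate
18 | C6-O-triethylsilyl C7-O-tert-butyldimethylsilyl bis-ether of diol 16 | C=CC[C@@](CO[Si](CC)(CC)CC)([C@@H](C)[C@H](O[Si](C)(C)C(C)(C)C)c1ccc(OC)c(OC)c1)CCC1(C)OCCO1 | intermediate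
19 | (2R,3R,4S)-2-allyl-4-[(tert-butyldimethylsilyl)oxy]-4-(3,4-dimethoxyphenyl)-3-methyl-2-[2-(2-methyl-1,3-dioxolan-2-yl)ethyl]butanal | C=CC[C@@](C=O)([C@@H](C)[C@H](O[Si](C)(C)C(C)(C)C)c1ccc(OC)c(OC)c1)CCC1(C)OCCO1 | intermediate
20 | (2R,3R,4S)-2-allyl-4-[(tert-butyldimethylsilyl)oxy]-4-(3,4-dimethoxyphenyl)-3-methyl-2-(3-oxobutyl)butanal (not isolated) | C=CC[C@@](C=O)([C@@H](C)[C@H](O[Si](C)(C)C(C)(C)C)c1ccc(OC)c(OC)c1)CCC(C)=O | intermediate
21 | (4S)-4-allyl-4-[(1S,2R)-1-[(tert-butyldimethylsilyl)oxy]-1-(3,4-dimethoxyphenyl)propan-2-yl]cyclohex-2-en-1-one | C=CC[C@@]1([C@@H](C)[C@H](O[Si](C)(C)C(C)(C)C)c2ccc(OC)c(OC)c2)CCC(=O)C=C1 | intermediate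
22 | tosylhydrazone of enone 21 | C=CC[C@@]1([C@@H](C)[C@H](O[Si](C)(C)C(C)(C)C)c2ccc(OC)c(OC)c2)CCC(=NNS(=O)(=O)c2ccc(C)cc2)C=C1 | intermediate
23 | (5R)-5-allyl-5-[(1S,2R)-1-[(tert-butyldimethylsilyl)oxy]-1-(3,4-dimethoxyphenyl)propan-2-yl]cyclohexa-1,3-diene | C=CC[C@@]1([C@@H](C)[C@H](O[Si](C)(C)C(C)(C)C)c2ccc(OC)c(OC)c2)CC=CC=C1 | intermediate
24 | (1S,4R,5S)-5-allyl-5-[(1S,2R)-1-[(tert-butyldimethylsilyl)oxy]-1-(3,4-dimethoxyphenyl)propan-2-yl]cyclohex-2-ene-1,4-diyl diacetate, trans, C3 acetate cis to the side chain | C=CC[C@@]1([C@@H](C)[C@H](O[Si](C)(C)C(C)(C)C)c2ccc(OC)c(OC)c2)C[C@H](OC(C)=O)C=C[C@H]1OC(C)=O | intermediate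
25 | (1R,4S,6S)-6-allyl-6-[(1S,2R)-1-[(tert-butyldimethylsilyl)oxy]-1-(3,4-dimethoxyphenyl)propan-2-yl]-4-hydroxycyclohex-2-en-1-yl acetate | C=CC[C@@]1([C@@H](C)[C@H](O[Si](C)(C)C(C)(C)C)c2ccc(OC)c(OC)c2)C[C@H](O)C=C[C@H]1OC(C)=O | intermediate
26 | (1R,4S,6S)-6-allyl-6-[(1S,2R)-1-[(tert-butyldimethylsilyl)oxy]-1-(3,4-dimethoxyphenyl)propan-2-yl]-4-methoxycyclohex-2-en-1-yl acetate | C=CC[C@@]1([C@@H](C)[C@H](O[Si](C)(C)C(C)(C)C)c2ccc(OC)c(OC)c2)C[C@H](OC)C=C[C@H]1OC(C)=O | intermediate
27 | (1R,4S,6S)-6-allyl-6-[(1S,2R)-1-[(tert-butyldimethylsilyl)oxy]-1-(3,4-dimethoxyphenyl)propan-2-yl]-4-methoxycyclohex-2-en-1-ol | C=CC[C@@]1([C@@H](C)[C@H](O[Si](C)(C)C(C)(C)C)c2ccc(OC)c(OC)c2)C[C@H](OC)C=C[C@H]1O | intermediate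
28 | (4S,6S)-6-allyl-6-[(1S,2R)-1-[(tert-butyldimethylsilyl)oxy]-1-(3,4-dimethoxyphenyl)propan-2-yl]-4-methoxycyclohex-2-en-1-one | C=CC[C@@]1([C@@H](C)[C@H](O[Si](C)(C)C(C)(C)C)c2ccc(OC)c(OC)c2)C[C@H](OC)C=CC1=O | intermediate
29 | (4S,6S)-6-allyl-6-[(1S,2R)-1-(3,4-dimethoxyphenyl)-1-hydroxypropan-2-yl]-4-methoxycyclohex-2-en-1-one | C=CC[C@@]1([C@@H](C)[C@H](O)c2ccc(OC)c(OC)c2)C[C@H](OC)C=CC1=O | target

**Step count**

Total: 18 steps. Longest linear sequence: 17 steps (steps 1–3 and 5–18 from veratraldehyde; step 4 is a one-step side branch).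

**Steps most likely to fail**

Step 13. Palladium may fail to discriminate the two diene faces, or may engage the allyl alkene (allylic oxidation or cyclisation through the 1,5-diene unit) instead of completing the 1,4-addition. The fallback sets out from diene 23 and returns at diacetate 24, using reagent approach plus one inversion instead of metal-face control. Singlet oxygen (O2, tetraphenylporphyrin, visible light, CH2Cl2, −20 °C) should add across C3 and C6 on the face away from the side chain to give the bicyclic endoperoxide F1. Thiourea in MeOH would reduce the O–O bond to the cis-enediol F2, with both hydroxyls on the allyl face. A Mitsunobu reaction (PPh3, DIAD, AcOH, THF) at the unhindered C3 hydroxyl would invert that centre and give the C3 acetate C6 alcohol F3. Acetylation (Ac2O, DMAP, pyridine) then gives 24.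

Step 5. SN2 displacement on the β-ketal iodide may be slow, so that E2 elimination of the iodide and double alkylation of the lactone take over. The fallback sets out from lactone 8 and returns at lactone 12, forming C1–C2 by conjugate addition instead of substitution. LiN(i-Pr)2 and Me3SiCl (THF, −78 °C) would give the silyl ketene acetal F4. Mukaiyama–Michael addition to methyl vinyl ketone (Sc(OTf)3 5 mol %, CH2Cl2, −78 °C, aqueous work-up) would give the keto lactone F5. Ketalisation (ethylene glycol, PPTS, benzene, reflux with water removal) then gives 12.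

Step 12. Deprotonation of the hydrazone may occur slowly or on the wrong side, and the dianion may decompose before sulfinate and nitrogen are lost. The fallback sets out from enone 21, bypasses hydrazone 22 and returns at diene 23. Kinetic deprotonation at C3 (LiN(i-Pr)2, THF, −78 °C) and trapping with PhNTf2 would give the cross-conjugated dienyl triflate F6. Palladium-catalysed formate reduction (Pd(OAc)2, PPh3, n-Bu3N, HCO2H, DMF, 60 °C) would replace the triflate by hydrogen and give 23.

**Further compounds**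

F1 | step 13 | endoperoxide of diene 23 (2,3-dioxabicyclo[2.2.2]oct-5-ene, O–O bridge from C3 to C6 on the allyl face) | C=CC[C@@]1([C@@H](C)[C@H](O[Si](C)(C)C(C)(C)C)c2ccc(OC)c(OC)c2)C[C@@H]2C=C[C@H]1OO2
F2 | step 13 | cis-cyclohex-2-ene-1,4-diol with both hydroxyls (C3 and C6) on the allyl face | C=CC[C@@]1([C@@H](C)[C@H](O[Si](C)(C)C(C)(C)C)c2ccc(OC)c(OC)c2)C[C@@H](O)C=C[C@H]1O
F3 | step 13 | C3 acetate (inverted, cis to the side chain) C6 alcohol | C=CC[C@@]1([C@@H](C)[C@H](O[Si](C)(C)C(C)(C)C)c2ccc(OC)c(OC)c2)C[C@H](OC(C)=O)C=C[C@H]1O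
F4 | step 5 | trimethylsilyl ketene acetal of lactone 8 | C[Si](C)(C)OC1=C[C@@H](C)[C@@H](c2ccc(OC)c(OC)c2)O1
F5 | step 5 | (3R,4R,5S)-5-(3,4-dimethoxyphenyl)-4-methyl-3-(3-oxobutyl)dihydrofuran-2(3H)-one | O=C1O[C@H](c2ccc(OC)c(OC)c2)[C@H](C)[C@H]1CCC(C)=O
F6 | step 12 | cyclohexa-1,5-dien-1-yl triflate from enone 21 (triflate on C4, alkenes C3=C4 and C5=C6) | C=CC[C@@]1([C@@H](C)[C@H](O[Si](C)(C)C(C)(C)C)c2ccc(OC)c(OC)c2)CC=C(OS(=O)(=O)C(F)(F)F)C=C1
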